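starting complex 21 mM; incoming ligand 5.00 equiv; time 20 h

    starting complex + incoming ligand ⇌ leaving ligand + complex with one exchanged (K1 = 0.10, k1 = 0.12 /M/h)
    complex with one exchanged + incoming ligand ⇌ leaving ligand + complex with two exchanged (K2 = 0.14, k2 = 0.15 /M/h)
    complex with two exchanged + incoming ligand ⇌ leaving ligand + complex with three exchanged (K3 = 0.092, k3 = 0.30 /M/h)
    complex with three exchanged + incoming ligand ⇌ leaving ligand + complex with four exchanged (K4 = 0.10, k4 = 0.15 /M/h)
    leaving ligand + incoming ligand ⇌ idle adduct, settled at all times (K5 = 17 /M)
    incoming ligand → decomposed reagent (k6 = 0.062 /h)

- what is said of leaving ligand includes idle adduct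
- run time (flask): 20 h

1. part of the starting complex that has reacted at 20 h
2. share of the unused incoming ligand that is free and not bound as idle adduct, at 20 h

The incoming ligand is the reagent I follow, because at the start its decay to decomposed reagent runs 25 times as fast as its forward use in step 1. So I first take c(incoming ligand) as a plain exponential with half-life 11 h, and the starting complex reacts with it as a pseudo-first-order partner.

Up to 20 h that curve encloses 1.20 M·h. This is the exposure, the area under c(incoming ligand) against time. The part of the starting complex reacted by the forward step is then x, one minus the exponential of minus 0.12 /M/h times the exposure.

My small table has two rows. At 10.0 h the exposure is 0.783 M·h and x is 8.96%; at 20 h they are 1.20 M·h and 13.4%. Reading down the exposure column, the second stretch adds less than the first, by 0.362 M·h, as the ligand decays. Reading across, x is the large term, and I compute two small corrections to it.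

Taking x to rise evenly, I estimate that exchange removes about 0.0282 M·h of exposure. For the return, with back constant 1.20 /M/h, I take the amounts of leaving ligand and complex with one exchanged as equal, as a rough assumption, and estimate that about 0.304% of the charge comes back. My c is therefore 12.8%.

For the free share, I count as a first estimate one leaving ligand per reacted complex, setting aside further exchanges, and take 0.0304 M of incoming ligand; that gives 1.78 mM of unbound leaving ligand, so I expect 97.1%.

The forecast, which starts from “Forward loss of starting complex”, gives 12.9% (range 12.3% to 13.4%) and 96.7% (range 96.2% to 97.1%), a free share lower than mine.

The simulation gives 12.9% and 96.7%. In this flask x stands 0.50 percentage points above the simulated c, and my corrections took off 0.6 points; my free share stands 0.40 points higher than the simulated one. The neighbouring flask charges 5.2 mM of starting complex at the same equivalents, so its exposure scales to 0.298 M·h and its x is 3.51%. The same two corrections now total 0.026 points, and that neighbouring flask gives 3.49%.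

The numbers are assumed, and the outcome is calculated.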